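**Retrosynthetic overview**

1. Last step: hydrogenolysis of sixteen benzyl ethers. Before it, both interflavan C4–C8 bonds are made by two successive Lewis-acid couplings of one electrophile, the 4-acetoxy gallocatechin 18: first onto C8 of tetra-O-benzyl-(+)-catechin 20, then onto C8 of the resulting dimer 22 (3,4-trans by attack anti to the C3 oxygen).
2. Acetate 18 comes from chromanone 16, in which C4 is held one oxidation level higher as a ketone; that oxygen becomes the leaving group of the couplings and is thereby removed again.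
3. Key disconnection of 16: ring C is cut at O1–C8a and C4a–C4, giving ring A as 3,5-bis(benzyloxy)benzyne and the acyclic anti aldol ester 8, which carries ring B, O1, C2, C3 and C4. One annulation thus supplies rings A and C of both gallocatechin units.
4. Enabling feature: in ring A, C8a (bearing O1) and C4a (bearing C4) are ortho neighbours and the C5 oxygen sits next to C4a. A 3,5-dialkoxybenzyne places a nucleophile meta to the flanking oxygen (C8a) and the ensuing aryl anion next to it (C4a); the four atoms O1–C2–C3–C4 then close ring C by a six-membered acyl transfer.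
5. Stereocentres and ring order: C2/C3 of both upper units come from an Evans syn glycolate aldol plus Mitsunobu inversion, and the lower unit from (+)-catechin. Rings B are bought, ring C of the gallocatechin unit forms in step 8 with ring A delivered in the same event, and the three flavan units are joined afterwards.

Key step: step 8

Remark: alcohol 17 and acetate 18 are drawn as the expected 3,4-trans epimers; their C4 configuration is erased on ionisation in steps 12 and 13, so a C4 epimer mixture would serve equally.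

**Route**

Step 1
Reactants: 1 (R)-4-benzyloxazolidin-2-one; 2 benzyloxyacetyl chloride
Product: 3 (R)-4-benzyl-3-[2-(benzyloxy)acetyl]oxazolidin-2-one
Conditions: Et3N, DMAP (cat.), CH2Cl2, 0 °C to rt
Reagents that add atoms: none
Why: N-acylation of the oxazolidinone with the acid chloride under amine/DMAP catalysis installs the glycolate on the auxiliary and touches no stereocentre.

Step 2
Reactants: 3 (R)-4-benzyl-3-[2-(benzyloxy)acetyl]oxazolidin-2-one; 4 3,4,5-tris(benzyloxy)benzaldehyde
Product: 6 (R)-4-benzyl-3-[(2R,3S)-2-(benzyloxy)-3-hydroxy-3-(3,4,5-tris(benzyloxy)phenyl)propanoyl]oxazolidin-2-one, via dibutylboron Z-enolate 5 (not isolated)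
Conditions: Bu2BOTf, iPr2NEt, CH2Cl2, 0 °C; then 4, −78 to 0 °C; then pH 7 buffer, MeOH, H2O2, 0 °C
Reagents that add atoms: none
Why: Evans syn aldol reaction, in which the Z boron enolate reacts through a closed chair transition state on the face away from the benzyl group of the (R)-auxiliary, which should set the alpha carbon (future flavan C3) as R in its final arrangement and the carbinol carbon (future flavan C2) as S, ready for inversion.

Step 3
Reactants: 6 (R)-4-benzyl-3-[(2R,3S)-2-(benzyloxy)-3-hydroxy-3-(3,4,5-tris(benzyloxy)phenyl)propanoyl]oxazolidin-2-one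
Product: 7 (1R,2R)-2-(benzyloxy)-3-[(R)-4-benzyl-2-oxooxazolidin-3-yl]-3-oxo-1-[3,4,5-tris(benzyloxy)phenyl]propyl 4-nitrobenzoate
Conditions: 4-nitrobenzoic acid, PPh3, DIAD, THF, 0 °C to rt
Reagents that add atoms: 4-nitrobenzoic acid, O=C(O)c1ccc(cc1)[N+](=O)[O-]
Why: Mitsunobu reaction, in which SN2 displacement of the activated benzylic oxygen by the carboxylate inverts the carbinol carbon to R and so gives the anti relationship that a 2,3-trans flavan requires, while allylic strain in the imide keeps the alpha hydrogen poorly aligned for elimination.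

Step 4
Reactants: 7 (1R,2R)-2-(benzyloxy)-3-[(R)-4-benzyl-2-oxooxazolidin-3-yl]-3-oxo-1-[3,4,5-tris(benzyloxy)phenyl]propyl 4-nitrobenzoate
Product: 8 methyl (2R,3R)-2-(benzyloxy)-3-hydroxy-3-[3,4,5-tris(benzyloxy)phenyl]propanoate
Conditions: K2CO3 (substoichiometric), MeOH–THF, 0 °C
Reagents that add atoms: methanol, CO
Why: base-mediated methanolysis (transesterification) should remove the activated 4-nitrobenzoate and exchange the auxiliary for a methyl ester without breaking a bond at either stereocentre, and the auxiliary is recovered.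

Step 5
Reactants: 9 3,5-bis(benzyloxy)phenol
Product: 10 2-bromo-3,5-bis(benzyloxy)phenol
Conditions: NBS, CH2Cl2, −78 °C to rt
Reagents that add atoms: N-bromosuccinimide, O=C1CCC(=O)N1Br
Why: electrophilic aromatic bromination, directed in a non-polar solvent at low temperature to the position ortho to the free hydroxyl, gives the bromide flanked by OH and OBn that the later silyl shift needs.

Step 6
Reactants: 10 2-bromo-3,5-bis(benzyloxy)phenol
Product: 11 [2-bromo-3,5-bis(benzyloxy)phenoxy]trimethylsilane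
Conditions: HMDS, THF, 70 °C
Reagents that add atoms: hexamethyldisilazane, C[Si](C)(C)N[Si](C)(C)C
Why: O-silylation of the phenol with HMDS needs no added base and prepares the oxygen-to-carbon silyl migration.

Step 7
Reactants: 11 [2-bromo-3,5-bis(benzyloxy)phenoxy]trimethylsilane
Product: 13 3,5-bis(benzyloxy)-2-(trimethylsilyl)phenyl trifluoromethanesulfonate, via lithium 2-silylphenoxide 12 (not isolated)
Conditions: n-BuLi, THF, −100 °C; then Tf2O, −100 to −78 °C
Reagents that add atoms: trifluoromethanesulfonic anhydride, O=S(=O)(OS(=O)(=O)C(F)(F)F)C(F)(F)F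
Why: bromine–lithium exchange followed by retro-Brook (1,3 oxygen-to-carbon silyl) rearrangement gives the ortho-silyl phenoxide, which Tf2O traps as the ortho-silylaryl triflate aryne precursor.

Step 8
Reactants: 8 methyl (2R,3R)-2-(benzyloxy)-3-hydroxy-3-[3,4,5-tris(benzyloxy)phenyl]propanoate; 13 3,5-bis(benzyloxy)-2-(trimethylsilyl)phenyl trifluoromethanesulfonate
Product: 16 (2R,3R)-3,5,7-tris(benzyloxy)-2-[3,4,5-tris(benzyloxy)phenyl]chroman-4-one, via 3,5-bis(benzyloxy)benzyne 14 (not isolated), via aryl caesium adduct 15 (not isolated)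
Conditions: 13 (1.5 equiv), CsF (3 equiv), THF, 65 °C
Reagents that add atoms: none
Why: Proposed new method: fluoride unmasks benzyne 14 from 13, the secondary hydroxyl O1 of 8 adds to the aryne carbon remote from the flanking benzyloxy group to form the O1–C8a bond, and the resulting aryl anion 15, located at C4a next to the inductively stabilising C5 oxygen, attacks the methyl ester carbonyl C4 and expels methoxide to form the C4a–C4 bond. The closest known reaction type is the fluoride-induced coupling of arynes with methyl salicylates to give xanthones (O-arylation followed by intramolecular acylation of the aryl anion), here transferred from a phenoxide to an aliphatic beta-hydroxy ester. Ring C is closed by a 6-exo-trig acyl substitution through a six-membered transition state, and ring A is delivered intact by the aryne. No stereocentre is created: C2 and C3 come from steps 2 and 3 and no bond to either is broken, and should C3 (alpha to the new ketone) enolise, the 2,3-trans arrangement drawn is also the thermodynamically favoured one. The step needs O-attack at C8a rather than C4a, secured by the known preference of 3-alkoxyarynes for nucleophilic attack meta to the alkoxy group, and cyclisation rather than protonation of the aryl anion, secured by the aprotic medium and the intramolecular six-membered trajectory; the weakly basic fluoride medium should spare the hydroxy ester from retro-aldol cleavage and elimination.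

Step 9
Reactants: 16 (2R,3R)-3,5,7-tris(benzyloxy)-2-[3,4,5-tris(benzyloxy)phenyl]chroman-4-one
Product: 17 (2R,3S,4R)-3,5,7-tris(benzyloxy)-2-[3,4,5-tris(benzyloxy)phenyl]chroman-4-ol
Conditions: NaBH4, THF–MeOH, 0 °C
Reagents that add atoms: none
Why: borohydride reduction of the aryl ketone should favour the 2,3-trans-3,4-trans alcohol, whose C4 configuration is of no consequence later.

Step 10
Reactants: 17 (2R,3S,4R)-3,5,7-tris(benzyloxy)-2-[3,4,5-tris(benzyloxy)phenyl]chroman-4-ol
Product: 18 (2R,3R,4R)-3,5,7-tris(benzyloxy)-2-[3,4,5-tris(benzyloxy)phenyl]chroman-4-yl acetate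
Conditions: Ac2O, pyridine, DMAP (cat.), CH2Cl2, 0 °C to rt
Reagents that add atoms: acetic anhydride, CC(=O)OC(C)=O
Why: DMAP-catalysed acylation converts the benzylic alcohol into the acetate leaving group used for cation generation (the C3 descriptor changes by priority only).

Step 11
Reactants: 19 (+)-catechin
Product: 20 5,7,3',4'-tetra-O-benzyl-(+)-catechin
Conditions: BnBr, K2CO3, DMF, 0 °C to rt
Reagents that add atoms: benzyl bromide, BrCc1ccccc1
Why: Williamson etherification, in which K2CO3 deprotonates the four phenols for benzylation while the far less acidic secondary 3-OH stays free.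

Step 12
Reactants: 18 (2R,3R,4R)-3,5,7-tris(benzyloxy)-2-[3,4,5-tris(benzyloxy)phenyl]chroman-4-yl acetate; 20 5,7,3',4'-tetra-O-benzyl-(+)-catechin
Product: 22 hexa-O-benzyl-(+)-gallocatechin-(4α→8)-tetra-O-benzyl-(+)-catechin (lower unit 3-OH free), via flavan-4-ylium triflate 21 (not isolated)
Conditions: 20 (3–4 equiv), TMSOTf (cat.), CH2Cl2, −78 °C
Reagents that add atoms: none
Why: Lewis-acid-promoted SN1 (Friedel–Crafts-type) flavan coupling, in which TMSOTf ionises the acetate to the cation triflate 21 stabilised by the ring A oxygens and C8 of 20 (its most nucleophilic position, used in excess to suppress self-condensation of 18) attacks anti to the C3 benzyloxy group of the 2,3-trans cation, which should set C4 as S (3,4-trans, 4α).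

Step 13
Reactants: 18 (2R,3R,4R)-3,5,7-tris(benzyloxy)-2-[3,4,5-tris(benzyloxy)phenyl]chroman-4-yl acetate; 22 hexa-O-benzyl-(+)-gallocatechin-(4α→8)-tetra-O-benzyl-(+)-catechin
Product: 24 hexadeca-O-benzyl prodelphinidin C2 (3-OH of the lowest unit free), via flavan-4-ylium acetoxytrifluoroborate 23 (not isolated)
Conditions: 22 (2 equiv, excess recovered), BF3·OEt2 (0.2 equiv), CH2Cl2, −78 to −40 °C
Reagents that add atoms: none
Why: Lewis-acid-promoted SN1 (Friedel–Crafts-type) flavan coupling with a different promoter, in which BF3·OEt2 ionises the acetate reversibly to the tight ion pair 23 (its acetoxytrifluoroborate counter-ion keeps the free cation at low concentration, which should curb over-coupling when the dimer cannot be used in large excess) and the cation is captured by C8 of the upper unit of 22 (activated by O1 and the C7 oxygen and less shielded than either C6 position) anti to its C3 benzyloxy group, which should set the second 3,4-trans (4α) interflavan bond.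

Step 14
Reactants: 24 hexadeca-O-benzyl prodelphinidin C2
Product: 25 prodelphinidin C2
Conditions: H2 (1 atm), Pd(OH)2/C, THF–MeOH–H2O, rt; then Sephadex LH-20
Reagents that add atoms: none
Why: catalytic hydrogenolysis should cleave all sixteen benzyl ethers, while the diarylmethine C4–C8 bonds and the ring C ether bonds are not reduced under these neutral conditions.

**Compound list**

1 | (R)-4-benzyloxazolidin-2-one | O=C1OC[C@@H](Cc2ccccc2)N1 | starting material
2 | benzyloxyacetyl chloride | O=C(Cl)COCc1ccccc1 | starting material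
3 | (R)-4-benzyl-3-[2-(benzyloxy)acetyl]oxazolidin-2-one | O=C(COCc1ccccc1)N1[C@H](Cc2ccccc2)COC1=O | intermediate
4 | 3,4,5-tris(benzyloxy)benzaldehyde | O=Cc1cc(OCc2ccccc2)c(OCc2ccccc2)c(OCc2ccccc2)c1 | starting material
5 | dibutylboron Z-enolate of 3 | CCCCB(CCCC)O/C(=C\OCc1ccccc1)N1[C@H](Cc2ccccc2)COC1=O | intermediate (not isolated)
6 | (R)-4-benzyl-3-[(2R,3S)-2-(benzyloxy)-3-hydroxy-3-(3,4,5-tris(benzyloxy)phenyl)propanoyl]oxazolidin-2-one | O[C@@H](c1cc(OCc2ccccc2)c(OCc2ccccc2)c(OCc2ccccc2)c1)[C@@H](OCc1ccccc1)C(=O)N1[C@H](Cc2ccccc2)COC1=O | intermediate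
7 | (1R,2R)-2-(benzyloxy)-3-[(R)-4-benzyl-2-oxooxazolidin-3-yl]-3-oxo-1-[3,4,5-tris(benzyloxy)phenyl]propyl 4-nitrobenzoate | O=C(O[C@H](c1cc(OCc2ccccc2)c(OCc2ccccc2)c(OCc2ccccc2)c1)[C@@H](OCc1ccccc1)C(=O)N1[C@H](Cc2ccccc2)COC1=O)c1ccc(cc1)[N+](=O)[O-] | intermediate
8 | methyl (2R,3R)-2-(benzyloxy)-3-hydroxy-3-[3,4,5-tris(benzyloxy)phenyl]propanoate | O[C@H](c1cc(OCc2ccccc2)c(OCc2ccccc2)c(OCc2ccccc2)c1)[C@@H](OCc1ccccc1)C(=O)OC | intermediate
9 | 3,5-bis(benzyloxy)phenol | Oc1cc(OCc2ccccc2)cc(OCc2ccccc2)c1 | starting material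
10 | 2-bromo-3,5-bis(benzyloxy)phenol | Oc1cc(OCc2ccccc2)cc(OCc2ccccc2)c1Br | intermediate
11 | [2-bromo-3,5-bis(benzyloxy)phenoxy]trimethylsilane | C[Si](C)(C)Oc1cc(OCc2ccccc2)cc(OCc2ccccc2)c1Br | intermediate
12 | lithium 3,5-bis(benzyloxy)-2-(trimethylsilyl)phenoxide | [Li+].[O-]c1cc(OCc2ccccc2)cc(OCc2ccccc2)c1[Si](C)(C)C | intermediate (not isolated)
13 | 3,5-bis(benzyloxy)-2-(trimethylsilyl)phenyl trifluoromethanesulfonate | C[Si](C)(C)c1c(OS(=O)(=O)C(F)(F)F)cc(OCc2ccccc2)cc1OCc1ccccc1 | intermediate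
14 | 3,5-bis(benzyloxy)benzyne | C1#CC(OCc2ccccc2)=CC(OCc2ccccc2)=C1 | intermediate (not isolated)
15 | caesium 2-{[(1R,2R)-2-(benzyloxy)-3-methoxy-3-oxo-1-(3,4,5-tris(benzyloxy)phenyl)propyl]oxy}-4,6-bis(benzyloxy)benzen-1-ide | [Cs+].[c-]1c(OCc2ccccc2)cc(OCc2ccccc2)cc1O[C@H](c1cc(OCc2ccccc2)c(OCc2ccccc2)c(OCc2ccccc2)c1)[C@@H](OCc1ccccc1)C(=O)OC | intermediate (not isolated)
16 | (2R,3R)-3,5,7-tris(benzyloxy)-2-[3,4,5-tris(benzyloxy)phenyl]chroman-4-one (2,3-trans) | O=C1c2c(OCc3ccccc3)cc(OCc3ccccc3)cc2O[C@H](c2cc(OCc3ccccc3)c(OCc3ccccc3)c(OCc3ccccc3)c2)[C@H]1OCc1ccccc1 | intermediate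
17 | (2R,3S,4R)-3,5,7-tris(benzyloxy)-2-[3,4,5-tris(benzyloxy)phenyl]chroman-4-ol (2,3-trans-3,4-trans) | O[C@@H]1c2c(OCc3ccccc3)cc(OCc3ccccc3)cc2O[C@H](c2cc(OCc3ccccc3)c(OCc3ccccc3)c(OCc3ccccc3)c2)[C@H]1OCc1ccccc1 | intermediate
18 | (2R,3R,4R)-3,5,7-tris(benzyloxy)-2-[3,4,5-tris(benzyloxy)phenyl]chroman-4-yl acetate (2,3-trans-3,4-trans) | CC(=O)O[C@@H]1c2c(OCc3ccccc3)cc(OCc3ccccc3)cc2O[C@H](c2cc(OCc3ccccc3)c(OCc3ccccc3)c(OCc3ccccc3)c2)[C@H]1OCc1ccccc1 | intermediate
19 | (+)-catechin, (2R,3S) | Oc1cc(O)c2c(c1)O[C@H](c1ccc(O)c(O)c1)[C@@H](O)C2 | starting material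
20 | 5,7,3',4'-tetra-O-benzyl-(+)-catechin | O(Cc3ccccc3)c1cc(OCc3ccccc3)c2c(c1)O[C@H](c1ccc(OCc3ccccc3)c(OCc3ccccc3)c1)[C@@H](O)C2 | intermediate
21 | (2R,3S)-3,5,7-tris(benzyloxy)-2-[3,4,5-tris(benzyloxy)phenyl]chroman-4-ylium triflate | [CH+]1c2c(OCc3ccccc3)cc(OCc3ccccc3)cc2O[C@H](c2cc(OCc3ccccc3)c(OCc3ccccc3)c(OCc3ccccc3)c2)[C@H]1OCc1ccccc1.[O-]S(=O)(=O)C(F)(F)F | intermediate (not isolated)
22 | 3,5,7,3',4',5'-hexa-O-benzyl-(+)-gallocatechin-(4α→8)-5,7,3',4'-tetra-O-benzyl-(+)-catechin (upper unit 2R,3S,4S; lower unit 2R,3S, 3-OH free) | O(Cc3ccccc3)c1cc(OCc3ccccc3)c2c(c1)O[C@H](c1cc(OCc3ccccc3)c(OCc3ccccc3)c(OCc3ccccc3)c1)[C@@H](OCc3ccccc3)[C@@H]2c1c(OCc3ccccc3)cc(OCc3ccccc3)c2c1O[C@H](c1ccc(OCc3ccccc3)c(OCc3ccccc3)c1)[C@@H](O)C2 | intermediate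
23 | (2R,3S)-3,5,7-tris(benzyloxy)-2-[3,4,5-tris(benzyloxy)phenyl]chroman-4-ylium acetoxytrifluoroborate | [CH+]1c2c(OCc3ccccc3)cc(OCc3ccccc3)cc2O[C@H](c2cc(OCc3ccccc3)c(OCc3ccccc3)c(OCc3ccccc3)c2)[C@H]1OCc1ccccc1.CC(=O)O[B-](F)(F)F | intermediate (not isolated)
24 | hexadeca-O-benzyl prodelphinidin C2: hexa-O-benzyl-(+)-gallocatechin-(4α→8)-hexa-O-benzyl-(+)-gallocatechin-(4α→8)-5,7,3',4'-tetra-O-benzyl-(+)-catechin (both upper units 2,3-trans-3,4-trans; 3-OH of the lowest unit free) | O(Cc3ccccc3)c1cc(OCc3ccccc3)c2c(c1)O[C@H](c1cc(OCc3ccccc3)c(OCc3ccccc3)c(OCc3ccccc3)c1)[C@@H](OCc3ccccc3)[C@@H]2c1c(OCc3ccccc3)cc(OCc3ccccc3)c2c1O[C@H](c1cc(OCc3ccccc3)c(OCc3ccccc3)c(OCc3ccccc3)c1)[C@@H](OCc3ccccc3)[C@@H]2c1c(OCc3ccccc3)cc(OCc3ccccc3)c2c1O[C@H](c1ccc(OCc3ccccc3)c(OCc3ccccc3)c1)[C@@H](O)C2 | intermediate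
25 | prodelphinidin C2, (+)-gallocatechin-(4α→8)-(+)-gallocatechin-(4α→8)-(+)-catechin | Oc1cc(O)c2c(c1)O[C@H](c1cc(O)c(O)c(O)c1)[C@@H](O)[C@@H]2c1c(O)cc(O)c2c1O[C@H](c1cc(O)c(O)c(O)c1)[C@@H](O)[C@@H]2c1c(O)cc(O)c2c1O[C@H](c1ccc(O)c(O)c1)[C@@H](O)C2 | target

**Step count**

Total steps: 14. Longest linear sequence: 10 (steps 1, 2, 3, 4, 8, 9, 10, 12, 13, 14).

**Steps most likely to fail**

Step 8 (proposed new method). What may go wrong: protonation of the aryl anion before it reaches the ester, so that only the open aryl ether forms; retro-aldol fragmentation or beta-elimination of the hydroxy ester in the basic fluoride medium; or sluggish addition of the hindered secondary alcohol to the aryne. The fallback uses known chemistry and forms O1–C2 first. It sets out from 6 and phenol 9: a Mitsunobu etherification (PPh3, DIAD, toluene, 0 °C) should invert the carbinol carbon and give the 3,5-bis(benzyloxy)phenyl ether imide F1. Hydrolysis with LiOH/H2O2 (THF–H2O, 0 °C) should release the aryloxy acid F2 and the auxiliary. Intramolecular Friedel–Crafts acylation of the phloroglucinol-type ring (trifluoroacetic anhydride, CH2Cl2, 0 °C) should then close ring C and rejoin the route at 16.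

Step 3. What may go wrong: elimination to the alpha-benzyloxy cinnamoyl imide, or partial ionisation of the activated benzylic oxygen with loss of stereochemical fidelity. The fallback avoids inversion and corrects C3 under thermodynamic control. It sets out from 2 and 4: commercial (S)-4-benzyloxazolidin-2-one is acylated with 2 as in step 1 to the enantiomeric glycolate imide F3. Its Evans syn aldol reaction with 4 should give the (2S,3R) syn adduct F4, whose carbinol carbon already has the configuration of flavan C2. Methanolysis (K2CO3, MeOH) should give the syn methyl ester F5. Annulation of F5 with 13 under the conditions of step 8 should give the 2,3-cis chromanone F6, and base-mediated equilibration at C3 through the enol (DBU, CH2Cl2, rt) should convert it into the more stable 2,3-trans isomer, rejoining the route at 16.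

Step 13. What may go wrong: competing attack at C6 of either unit of 22, and further coupling of 24 with 18 to higher oligomers, because the dimer cannot be used in large excess.

**Further compounds**

F1 | step 8 | (R)-4-benzyl-3-[(2R,3R)-2-(benzyloxy)-3-[3,5-bis(benzyloxy)phenoxy]-3-(3,4,5-tris(benzyloxy)phenyl)propanoyl]oxazolidin-2-one | c1c(OCc2ccccc2)cc(OCc2ccccc2)cc1O[C@H](c1cc(OCc2ccccc2)c(OCc2ccccc2)c(OCc2ccccc2)c1)[C@@H](OCc1ccccc1)C(=O)N1[C@H](Cc2ccccc2)COC1=O
F2 | step 8 | (2R,3R)-2-(benzyloxy)-3-[3,5-bis(benzyloxy)phenoxy]-3-[3,4,5-tris(benzyloxy)phenyl]propanoic acid | c1c(OCc2ccccc2)cc(OCc2ccccc2)cc1O[C@H](c1cc(OCc2ccccc2)c(OCc2ccccc2)c(OCc2ccccc2)c1)[C@@H](OCc1ccccc1)C(=O)O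
F3 | step 3 | (S)-4-benzyl-3-[2-(benzyloxy)acetyl]oxazolidin-2-one | O=C(COCc1ccccc1)N1[C@@H](Cc2ccccc2)COC1=O
F4 | step 3 | (S)-4-benzyl-3-[(2S,3R)-2-(benzyloxy)-3-hydroxy-3-(3,4,5-tris(benzyloxy)phenyl)propanoyl]oxazolidin-2-one | O[C@H](c1cc(OCc2ccccc2)c(OCc2ccccc2)c(OCc2ccccc2)c1)[C@H](OCc1ccccc1)C(=O)N1[C@@H](Cc2ccccc2)COC1=O
F5 | step 3 | methyl (2S,3R)-2-(benzyloxy)-3-hydroxy-3-[3,4,5-tris(benzyloxy)phenyl]propanoate | O[C@H](c1cc(OCc2ccccc2)c(OCc2ccccc2)c(OCc2ccccc2)c1)[C@H](OCc1ccccc1)C(=O)OC
F6 | step 3 | (2R,3S)-3,5,7-tris(benzyloxy)-2-[3,4,5-tris(benzyloxy)phenyl]chroman-4-one (2,3-cis) | O=C1c2c(OCc3ccccc3)cc(OCc3ccccc3)cc2O[C@H](c2cc(OCc3ccccc3)c(OCc3ccccc3)c(OCc3ccccc3)c2)[C@@H]1OCc1ccccc1
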